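**Retrosynthetic overview**
1. Target 19 ⇐ O6-benzyl ether 18 ⇐ diaryl ketone 16: the bridge carbon C9 is carried as a ketone and reduced to CH2 at the end.
2. Ring C (C1'–C6') of 16 ⇐ ynone 11 + ketene-acetal diene 13 by [4+2] benzannulation, forming C2'–C3' and C1'–C6'. The feature used is ring C itself: 6'-OMe and 4'-OH meta to each other, CH2OMe on C2' and C1' on C9, the pattern this diene leaves on an alkyne whose activating carbonyl is C9.
3. Ynone 11 ⇐ 5-iodoisocoumarin 9 + CO + alkyne 10 (C9 comes from CO).
4. Isocoumarin 9 ⇐ keto ester 8 ⇐ iodinated orsellinate 4 ⇐ methyl orsellinate 1 (lateral lithiation and acylation in place of a C–H annulation next to the halogen).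
5. Ring order: ring A (benzo ring, purchased), ring B (pyranone, step 5), ring C (step 8).

Key step: step 8

Remark: the target is achiral; the only stereocentre on the way (C9 of carbinol 17) is formed racemic and removed in step 10. Isocoumarin numbering is used (C1 lactone carbonyl, O2, C3 to C8a; C9 bridge; C1' to C6' ring C), and 1, 5, 10 and 12 are taken as purchasable.

**Step 1**
Reactants: 1 methyl 2,4-dihydroxy-6-methylbenzoate (methyl orsellinate)
Product: 2 methyl 4-(benzyloxy)-2-hydroxy-6-methylbenzoate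
Conditions: BnBr (1.05 equiv), K2CO3, acetone, reflux
Reagents that add atoms: benzyl bromide, BrCc1ccccc1
Why: Williamson etherification should take the free 4-OH only, because the 2-OH is hydrogen-bonded to the ester carbonyl and is much less nucleophilic.

**Step 2**
Reactants: 2 methyl 4-(benzyloxy)-2-hydroxy-6-methylbenzoate
Product: 3 methyl 4-(benzyloxy)-2-methoxy-6-methylbenzoate
Conditions: MeI, K2CO3, DMF, 50 °C
Reagents that add atoms: iodomethane, CI
Why: Williamson O-methylation of the chelated phenol under more forcing conditions fixes the future 8-OMe.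

**Step 3**
Reactants: 3 methyl 4-(benzyloxy)-2-methoxy-6-methylbenzoate
Product: 4 methyl 4-(benzyloxy)-3-iodo-6-methoxy-2-methylbenzoate
Conditions: NIS, CF3CO2H (cat.), MeCN, 0 °C → rt
Reagents that add atoms: N-iodosuccinimide, O=C1CCC(=O)N1I
Why: Electrophilic aromatic iodination should go to the carbon para to OMe, ortho to OBn and ortho to the methyl group (future C5) rather than to the carbon between the two ethers, as 3,5-dialkoxytoluenes generally do.

**Step 4**
Reactants: 4 methyl 4-(benzyloxy)-3-iodo-6-methoxy-2-methylbenzoate; 5 N-methoxy-N-methylacetamide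
Product: 8 methyl 4-(benzyloxy)-3-iodo-6-methoxy-2-(2-oxopropyl)benzoate, via benzylic lithium species 6 (not isolated), via lithium hemiaminal alkoxide 7 (not isolated)
Conditions: LiN(iPr)2 (1.2 equiv), THF, −78 °C; then 5, −78 → −30 °C; aq. NH4Cl
Reagents that add atoms: none
Why: Lateral lithiation of the ortho-toluate gives the ester-stabilised benzylic anion 6, whose acylation by the N-methoxy-N-methylamide stops at the chelated adduct 7 and releases the methyl ketone only on work-up; the iodide has no ortho hydrogen, so halogen migration and aryne formation are closed.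

**Step 5**
Reactants: 8 methyl 4-(benzyloxy)-3-iodo-6-methoxy-2-(2-oxopropyl)benzoate
Product: 9 6-(benzyloxy)-5-iodo-8-methoxy-3-methyl-1H-isochromen-1-one
Conditions: p-TsOH·H2O (cat.), toluene, reflux (MeOH distilled off)
Reagents that add atoms: none
Why: Acid-catalysed enol lactonisation, in which the aryl-conjugated enol oxygen attacks the ester carbonyl (6-exo-trig) with loss of methanol, closes ring B; acid avoids the C-acylation to a naphthalenediol that base would open.

**Step 6**
Reactants: 9 6-(benzyloxy)-5-iodo-8-methoxy-3-methyl-1H-isochromen-1-one; 10 3-methoxyprop-1-yne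
Product: 11 6-(benzyloxy)-8-methoxy-5-(4-methoxybut-2-ynoyl)-3-methyl-1H-isochromen-1-one
Conditions: CO (1 atm), PdCl2(PPh3)2 (cat.), CuI (cat.), Et3N, THF, rt → 45 °C
Reagents that add atoms: carbon monoxide, [C-]#[O+]
Why: Carbonylative Sonogashira coupling (oxidative addition of the C5–I bond to zerovalent palladium, CO insertion, transfer of the copper acetylide, reductive elimination) should give the ynone, since the two flanking groups slow direct alkynylation and the iodide reacts under mild conditions.

**Step 7**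
Reactants: 12 4,4-dimethoxybut-3-en-2-one
Product: 13 1,1-dimethoxy-3-(trimethylsilyloxy)buta-1,3-diene
Conditions: Me3SiCl, Et3N, ZnCl2 (cat.), toluene, 40 °C; filtration, distillation under reduced pressure, used fresh
Reagents that add atoms: chlorotrimethylsilane, C[Si](C)(C)Cl
Why: Soft enolisation and O-silylation of the methyl ketone (the only enolisable site) gives the silyl dienol ether, the standard preparation of this diene.

**Step 8**
Reactants: 11 6-(benzyloxy)-8-methoxy-5-(4-methoxybut-2-ynoyl)-3-methyl-1H-isochromen-1-one; 13 1,1-dimethoxy-3-(trimethylsilyloxy)buta-1,3-diene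
Product: 16 6-(benzyloxy)-5-[4-hydroxy-2-methoxy-6-(methoxymethyl)benzoyl]-8-methoxy-3-methyl-1H-isochromen-1-one, via cyclohexadiene cycloadduct 14 (not isolated), via aryl trimethylsilyl ether 15 (not isolated)
Conditions: 13 (3 equiv), toluene, 25 → 90 °C; then 1 M HCl, THF, 0 °C
Reagents that add atoms: none
Why: The ketene acetal and the silyl enol ether make the CH2 terminus of the diene (future C3') its nucleophilic end, so it adds to the β-carbon of the ynone (future C2', bearing CH2OMe) while the ketene-acetal carbon (future C6') bonds to the α-carbon (future C1') in an asynchronous Diels–Alder reaction; cyclohexa-1,4-diene 14 then loses methanol by 1,4-elimination to aromatise to 15, and dilute acid cleaves the silyl ether to phenol 16. The closest known reaction type is the Diels–Alder benzannulation of 1,1-dialkoxy-3-silyloxybuta-1,3-dienes with acetylenic ketones and esters, with aromatisation by loss of alcohol. Ring C closes by intermolecular [4+2] cycloaddition, both ring bonds (C2'–C3' and C1'–C6') coming from the one cycloaddition. No stereocentre is formed. The step needs regioselectivity (OMe ortho and OH para to C9), which the matched polarity of diene and ynone secures, and chemoselectivity for the alkyne, which is the only electron-poor π-bond because C3=C4 of ring B is an electron-rich enol-ester alkene and O6 is benzylated, so no oxa-Michael closure to a chromone can compete.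

**Step 9**
Reactants: 16 6-(benzyloxy)-5-[4-hydroxy-2-methoxy-6-(methoxymethyl)benzoyl]-8-methoxy-3-methyl-1H-isochromen-1-one
Product: 17 rac-6-(benzyloxy)-5-{hydroxy[4-hydroxy-2-methoxy-6-(methoxymethyl)phenyl]methyl}-8-methoxy-3-methyl-1H-isochromen-1-one
Conditions: NaBH4, THF–MeOH, 0 °C → rt; crude carbinol taken on
Reagents that add atoms: none
Why: Borohydride 1,2-reduction of the diaryl ketone should leave the conjugated lactone untouched at this temperature; C9 is formed racemic without control, and any diarylmethane 18 formed by further reduction through the para-quinone methide converges in step 10.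

**Step 10**
Reactants: 17 rac-6-(benzyloxy)-5-{hydroxy[4-hydroxy-2-methoxy-6-(methoxymethyl)phenyl]methyl}-8-methoxy-3-methyl-1H-isochromen-1-one
Product: 18 6-(benzyloxy)-5-[4-hydroxy-2-methoxy-6-(methoxymethyl)benzyl]-8-methoxy-3-methyl-1H-isochromen-1-one
Conditions: Et3SiH (5 equiv), CF3CO2H, CH2Cl2, −10 → 0 °C (acid added last)
Reagents that add atoms: none
Why: Ionic hydrogenation: the carbinol ionises to a diarylmethyl cation stabilised by 4'-OH/6'-OMe and 6-OBn/8-OMe and is trapped by silane hydride, whereas the C2' CH2OMe is meta to both ring C donors and should not ionise.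

**Step 11**
Reactants: 18 6-(benzyloxy)-5-[4-hydroxy-2-methoxy-6-(methoxymethyl)benzyl]-8-methoxy-3-methyl-1H-isochromen-1-one
Product: 19 6-hydroxy-5-[4-hydroxy-2-methoxy-6-(methoxymethyl)benzyl]-8-methoxy-3-methyl-1H-isochromen-1-one (target)
Conditions: H2 (1 atm), 10% Pd/C, EtOAc, rt; stopped after one equivalent of H2
Reagents that add atoms: none
Why: Hydrogenolysis of the aryl benzyl ether should be much faster than cleavage of the hindered, electron-rich ArCH2–OMe ether or saturation of the C3=C4 bond of ring B.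

**Compound list**
1 | methyl 2,4-dihydroxy-6-methylbenzoate | COC(=O)c1c(C)cc(O)cc1O | starting material
2 | methyl 4-(benzyloxy)-2-hydroxy-6-methylbenzoate | COC(=O)c1c(C)cc(OCc2ccccc2)cc1O | intermediate
3 | methyl 4-(benzyloxy)-2-methoxy-6-methylbenzoate | COC(=O)c1c(C)cc(OCc2ccccc2)cc1OC | intermediate
4 | methyl 4-(benzyloxy)-3-iodo-6-methoxy-2-methylbenzoate | COC(=O)c1c(C)c(I)c(OCc2ccccc2)cc1OC | intermediate
5 | N-methoxy-N-methylacetamide | CC(=O)N(C)OC | starting material
6 | {[3-(benzyloxy)-2-iodo-5-methoxy-6-(methoxycarbonyl)phenyl]methyl}lithium | [Li]Cc1c(I)c(OCc2ccccc2)cc(OC)c1C(=O)OC | intermediate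
7 | lithium 1-[3-(benzyloxy)-2-iodo-5-methoxy-6-(methoxycarbonyl)phenyl]-2-[methoxy(methyl)amino]propan-2-olate | CC(O[Li])(Cc1c(I)c(OCc2ccccc2)cc(OC)c1C(=O)OC)N(C)OC | intermediate
8 | methyl 4-(benzyloxy)-3-iodo-6-methoxy-2-(2-oxopropyl)benzoate | COC(=O)c1c(CC(C)=O)c(I)c(OCc2ccccc2)cc1OC | intermediate
9 | 6-(benzyloxy)-5-iodo-8-methoxy-3-methyl-1H-isochromen-1-one | Cc1cc2c(I)c(OCc3ccccc3)cc(OC)c2c(=O)o1 | intermediate
10 | 3-methoxyprop-1-yne | COCC#C | starting material
11 | 6-(benzyloxy)-8-methoxy-5-(4-methoxybut-2-ynoyl)-3-methyl-1H-isochromen-1-one | COCC#CC(=O)c1c(OCc2ccccc2)cc(OC)c2c(=O)oc(C)cc12 | intermediate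
12 | 4,4-dimethoxybut-3-en-2-one | COC(OC)=CC(C)=O | starting material
13 | 1,1-dimethoxy-3-(trimethylsilyloxy)buta-1,3-diene | COC(OC)=CC(=C)O[Si](C)(C)C | intermediate
14 | 6-(benzyloxy)-5-{[6,6-dimethoxy-2-(methoxymethyl)-4-(trimethylsilyloxy)cyclohexa-1,4-dien-1-yl]carbonyl}-8-methoxy-3-methyl-1H-isochromen-1-one | COCC1=C(C(=O)c2c(OCc3ccccc3)cc(OC)c3c(=O)oc(C)cc23)C(OC)(OC)C=C(O[Si](C)(C)C)C1 | intermediate
15 | 6-(benzyloxy)-8-methoxy-5-[2-methoxy-6-(methoxymethyl)-4-(trimethylsilyloxy)benzoyl]-3-methyl-1H-isochromen-1-one | COCc1cc(O[Si](C)(C)C)cc(OC)c1C(=O)c1c(OCc2ccccc2)cc(OC)c2c(=O)oc(C)cc12 | intermediate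
16 | 6-(benzyloxy)-5-[4-hydroxy-2-methoxy-6-(methoxymethyl)benzoyl]-8-methoxy-3-methyl-1H-isochromen-1-one | COCc1cc(O)cc(OC)c1C(=O)c1c(OCc2ccccc2)cc(OC)c2c(=O)oc(C)cc12 | intermediate
17 | rac-6-(benzyloxy)-5-{hydroxy[4-hydroxy-2-methoxy-6-(methoxymethyl)phenyl]methyl}-8-methoxy-3-methyl-1H-isochromen-1-one (racemic at C9) | COCc1cc(O)cc(OC)c1C(O)c1c(OCc2ccccc2)cc(OC)c2c(=O)oc(C)cc12 | intermediate
18 | 6-(benzyloxy)-5-[4-hydroxy-2-methoxy-6-(methoxymethyl)benzyl]-8-methoxy-3-methyl-1H-isochromen-1-one | COCc1cc(O)cc(OC)c1Cc1c(OCc2ccccc2)cc(OC)c2c(=O)oc(C)cc12 | intermediate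
19 | 6-hydroxy-5-[4-hydroxy-2-methoxy-6-(methoxymethyl)benzyl]-8-methoxy-3-methyl-1H-isochromen-1-one | COCc1cc(O)cc(OC)c1Cc1c(O)cc(OC)c2c(=O)oc(C)cc12 | target

**Step count**
Total: 11 steps. Longest linear sequence: 10 steps (steps 1 to 6 and 8 to 11, from 1 to 19); step 7 makes diene 13 in one step from 12.

**Steps most likely to fail**

Step 8 (key step). The second ring bond (C1'–C6') must form at the α-carbon next to an aroyl group that already has two ortho substituents. Ring closure may therefore lag behind the first C–C bond, so that open-chain conjugate adducts build up while the diene is lost by protonation and oligomerisation. The fallback builds ring C by the same cycloaddition on an unhindered acetylenic ester and then joins it to C5 through C9. It sets out from 10, 13 and 9 and comes back to the route at 19.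
- Alkyne 10 is deprotonated (nBuLi, THF, −78 °C) and acylated with ClCO2Me to methyl 4-methoxybut-2-ynoate F1.
- F1 and 13 in toluene at 80 °C should give the cycloadduct methyl 6,6-dimethoxy-2-(methoxymethyl)-4-(trimethylsilyloxy)cyclohexa-1,4-diene-1-carboxylate F2, which loses methanol to methyl 2-methoxy-6-(methoxymethyl)-4-(trimethylsilyloxy)benzoate F3; dilute HCl then gives methyl 4-hydroxy-2-methoxy-6-(methoxymethyl)benzoate F4.
- Benzylation (BnBr, K2CO3, DMF) gives methyl 4-(benzyloxy)-2-methoxy-6-(methoxymethyl)benzoate F5, LiAlH4 in THF reduces it to [4-(benzyloxy)-2-methoxy-6-(methoxymethyl)phenyl]methanol F6, and MnO2 in CH2Cl2 oxidises this to 4-(benzyloxy)-2-methoxy-6-(methoxymethyl)benzaldehyde F7.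
- Iodine–magnesium exchange on 9 (iPrMgCl·LiCl, THF, −30 °C) gives [6-(benzyloxy)-8-methoxy-3-methyl-1-oxo-1H-isochromen-5-yl]magnesium chloride F8, which should add to F7 to give rac-6-(benzyloxy)-5-{[4-(benzyloxy)-2-methoxy-6-(methoxymethyl)phenyl](hydroxy)methyl}-8-methoxy-3-methyl-1H-isochromen-1-one F9.
- Et3SiH and CF3CO2H in CH2Cl2 reduce F9 to 6-(benzyloxy)-5-[4-(benzyloxy)-2-methoxy-6-(methoxymethyl)benzyl]-8-methoxy-3-methyl-1H-isochromen-1-one F10, and hydrogenolysis of both benzyl ethers (H2, 10% Pd/C, EtOAc) gives 19.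

Step 6. Direct alkynylation without CO uptake may compete, oxidative addition and CO insertion may be slow at the flanked, electron-rich C5–I bond, and the amine may isomerise the propargylic ynone to an allenyl ketone. The fallback replaces the catalytic carbonylation by a stoichiometric aryl-metal addition and an oxidation. It sets out from 9 and 10 and comes back at 11.
- Exchange on 9 with iPrMgCl·LiCl (THF, −30 °C) gives [6-(benzyloxy)-8-methoxy-3-methyl-1-oxo-1H-isochromen-5-yl]magnesium chloride F8.
- Alkyne 10 is formylated (nBuLi, THF, −78 °C; DMF; quench into aq. KH2PO4) to 4-methoxybut-2-ynal F11.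
- F8 should add to F11 at −30 °C to give rac-6-(benzyloxy)-5-(1-hydroxy-4-methoxybut-2-yn-1-yl)-8-methoxy-3-methyl-1H-isochromen-1-one F12, which MnO2 in CH2Cl2 should oxidise to ynone 11.

Step 9. Hydride delivery to a ketone shielded by four ortho substituents and deactivated as its para-phenoxide in the basic medium may be slow, and prolonged exposure may let borohydride attack the lactone. The fallback reduces under acid instead, where the ketone is protonated and not deprotonated. It sets out from 16 and comes back at 18, passing over 17: Et3SiH in CF3CO2H/CH2Cl2 at rt to 40 °C should reduce the para-hydroxy, ortho-methoxy diaryl ketone directly to the methylene. No new compound is made.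

**Further compounds**
F1 | step 8 | methyl 4-methoxybut-2-ynoate | COCC#CC(=O)OC
F2 | step 8 | methyl 6,6-dimethoxy-2-(methoxymethyl)-4-(trimethylsilyloxy)cyclohexa-1,4-diene-1-carboxylate | COCC1=C(C(=O)OC)C(OC)(OC)C=C(O[Si](C)(C)C)C1
F3 | step 8 | methyl 2-methoxy-6-(methoxymethyl)-4-(trimethylsilyloxy)benzoate | COCc1cc(O[Si](C)(C)C)cc(OC)c1C(=O)OC
F4 | step 8 | methyl 4-hydroxy-2-methoxy-6-(methoxymethyl)benzoate | COCc1cc(O)cc(OC)c1C(=O)OC
F5 | step 8 | methyl 4-(benzyloxy)-2-methoxy-6-(methoxymethyl)benzoate | COCc1cc(OCc2ccccc2)cc(OC)c1C(=O)OC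
F6 | step 8 | [4-(benzyloxy)-2-methoxy-6-(methoxymethyl)phenyl]methanol | COCc1cc(OCc2ccccc2)cc(OC)c1CO
F7 | step 8 | 4-(benzyloxy)-2-methoxy-6-(methoxymethyl)benzaldehyde | COCc1cc(OCc2ccccc2)cc(OC)c1C=O
F8 | step 8 | [6-(benzyloxy)-8-methoxy-3-methyl-1-oxo-1H-isochromen-5-yl]magnesium chloride | Cc1cc2c([Mg]Cl)c(OCc3ccccc3)cc(OC)c2c(=O)o1
F9 | step 8 | rac-6-(benzyloxy)-5-{[4-(benzyloxy)-2-methoxy-6-(methoxymethyl)phenyl](hydroxy)methyl}-8-methoxy-3-methyl-1H-isochromen-1-one | COCc1cc(OCc2ccccc2)cc(OC)c1C(O)c1c(OCc2ccccc2)cc(OC)c2c(=O)oc(C)cc12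
F10 | step 8 | 6-(benzyloxy)-5-[4-(benzyloxy)-2-methoxy-6-(methoxymethyl)benzyl]-8-methoxy-3-methyl-1H-isochromen-1-one | COCc1cc(OCc2ccccc2)cc(OC)c1Cc1c(OCc2ccccc2)cc(OC)c2c(=O)oc(C)cc12
F11 | step 6 | 4-methoxybut-2-ynal | COCC#CC=O
F12 | step 6 | rac-6-(benzyloxy)-5-(1-hydroxy-4-methoxybut-2-yn-1-yl)-8-methoxy-3-methyl-1H-isochromen-1-one | COCC#CC(O)c1c(OCc2ccccc2)cc(OC)c2c(=O)oc(C)cc12
F0 | step 9 | none | none
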